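**Retrosynthetic overview**
- Target 11 comes from a 2'-hydroxychalcone → flavone sequence (I2/DMSO) on a trans-benzodioxane aldehyde, which is built from 5-hydroxyvanillin and a chiral C3 unit.
- The benzodioxane ring forms first, by intramolecular benzylic C–H/O–H coupling (electrochemical, HFIP) on an aryl ether of 5-hydroxyvanillin. The C3 stereocenter of that ether is fixed by an SN2 (Mitsunobu) reaction on an alcohol made from (R)-benzyl glycidyl ether.
- The pyranone ring of the flavone is formed last, followed by hydrogenolysis of the benzyl ether.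
- Stereochemistry: C3 comes from the chiral epoxide. C2 is set trans to C3 by substrate control in the cyclization.

**Assumptions**
- (R)-Benzyl glycidyl ether, 5-hydroxyvanillin, 4-bromo-2-methoxyphenol and 2,4,6-trihydroxyacetophenone are commercial.
- In the Mitsunobu step the 4-OH of 5-hydroxyvanillin (para to CHO, most acidic) reacts in preference to the 3-OH.

---

**Step 1**
Reactants: 1 (4-bromo-2-methoxyphenol)
Product: 2 (tert-butyl(4-bromo-2-methoxyphenoxy)dimethylsilane)
Conditions: TBSCl, imidazole, DMF, rt, 4 h
Reagents that add atoms: TBSCl, CC(C)(C)[Si](C)(C)Cl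
Why: Standard silyl protection of the phenol so that the aryl Grignard can be made in step 2. It is also the oxidation-compatible phenol protecting group for step 4.

**Step 2**
Reactants: 2; 3 ((R)-benzyl glycidyl ether)
Product: 4 ((2R)-1-(benzyloxy)-3-[4-(TBSO)-3-methoxyphenyl]propan-2-ol)
Conditions: (i) Mg, THF, reflux; (ii) 3, CuI (10 mol%), THF, −20 → 0 °C
Reagents that add atoms: none
Why: Cu-catalysed Grignard opening of a terminal epoxide (SN2 at CH2). The stereocenter is not touched, so the (R)-epoxide gives the (R)-alcohol.

**Step 3**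
Reactants: 4; 5 (5-hydroxyvanillin)
Product: 6 (4-{[(2S)-1-(benzyloxy)-3-(4-TBSO-3-methoxyphenyl)propan-2-yl]oxy}-3-hydroxy-5-methoxybenzaldehyde)
Conditions: PPh3, DIAD, THF, 0 °C → rt, 16 h
Reagents that add atoms: none
Why: Mitsunobu etherification. The betaine deprotonates the most acidic phenol (4-OH, para to CHO), and SN2 at the secondary carbinol inverts it, giving the (S)-ether. The 3-OH stays free for the ring closure.

**Step 4**
Reactants: 6
Product: 7 ((2R,3R)-3-[(benzyloxy)methyl]-2-(4-TBSO-3-methoxyphenyl)-5-methoxy-2,3-dihydro-1,4-benzodioxine-7-carbaldehyde)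
Conditions: Undivided cell, graphite anode, Pt cathode, 0.1 M Et4NBF4, HFIP/CH2Cl2 (1:4), 2,6-lutidine (0.3 equiv), constant current (about 3 mA, 2.5 F/mol), rt, N2
Reagents that add atoms: none (net loss of H2 at the cathode)
Why: Proposed new method: intramolecular dehydrogenative benzylic C(sp3)–H/phenol O–H etherification that closes a 1,4-benzodioxane.
- Mechanism: anodic oxidation of the most electron-rich ring (the siloxy/methoxy aryl, with no electron-withdrawing group) gives an arene radical cation in HFIP. Benzylic deprotonation gives a radical, which is oxidized again to a benzylic cation. The pendant 3-OH then closes the six-membered ring.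
- Stereochemistry: C3 is untouched. The new C2 centre is set trans (both substituents pseudo-equatorial) by kinetic attack and by reversible HFIP ionization of the p-siloxybenzyl aryl ether.
- Closest known reactions: anodic or DDQ benzylic C–H etherification to isochromans and chromans, and quinone-methide trapping by phenols in lignin chemistry.

**Step 5**
Reactants: 7; 8 (2,4,6-trihydroxyacetophenone)
Product: 9 ((E)-chalcone with free guaiacyl OH and CH2OBn: 1-(2,4,6-trihydroxyphenyl)-3-[(2R,3R)-benzodioxan-7-yl]propenone)
Conditions: KOH (6 equiv), EtOH/H2O, rt, 48 h, N2; then aq. HCl to pH 2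
Reagents that add atoms: none (KOH/H2O only supply H)
Why: Claisen–Schmidt aldol condensation, giving the E-enone. Hydroxide also cleaves the aryl O–TBS bond in situ, which frees the guaiacyl 4-OH. The benzodioxane stereocenters are not epimerizable under these conditions.

**Step 6**
Reactants: 9
Product: 10 (flavone: 5,7-dihydroxy-2-[(2R,3R)-3-(benzyloxymethyl)-2-(4-hydroxy-3-methoxyphenyl)-5-methoxybenzodioxan-7-yl]chromen-4-one)
Conditions: I2 (0.2 equiv), DMSO, 130 °C, 3 h; then aq. Na2S2O3
Reagents that add atoms: none
Why: I2/DMSO oxidative cyclization of a 2'-hydroxychalcone (iodination, oxa-Michael addition, elimination) forms the chromone ring. No stereocenter is involved.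

**Step 7**
Reactants: 10
Product: 11 (5'-methoxyhydnocarpin)
Conditions: H2 (1 atm), 10% Pd/C, THF/MeOH, rt, 3 h
Reagents that add atoms: none
Why: Hydrogenolysis of the primary benzyl ether (toluene is lost) to the CH2OH. The flavone C2=C3 bond survives short low-pressure hydrogenolysis, and both stereocenters are unchanged.

---

**Compound list**

| # | Name | SMILES | Role |
|---|---|---|---|
| 1 | 4-Bromo-2-methoxyphenol | COc1cc(Br)ccc1O | starting material |
| 2 | tert-Butyl(4-bromo-2-methoxyphenoxy)dimethylsilane | COc1cc(Br)ccc1O[Si](C)(C)C(C)(C)C | intermediate |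
| 3 | (R)-Benzyl glycidyl ether | C1O[C@H]1COCc2ccccc2 | starting material |
| 4 | (2R)-1-(Benzyloxy)-3-[4-(TBSO)-3-methoxyphenyl]propan-2-ol | COc1cc(C[C@@H](O)COCc2ccccc2)ccc1O[Si](C)(C)C(C)(C)C | intermediate |
| 5 | 5-Hydroxyvanillin (3,4-dihydroxy-5-methoxybenzaldehyde) | COc1cc(C=O)cc(O)c1O | starting material |
| 6 | Aryl ether (2S) from Mitsunobu | COc1cc(C=O)cc(O)c1O[C@H](COCc2ccccc2)Cc3ccc(O[Si](C)(C)C(C)(C)C)c(OC)c3 | intermediate |
| 7 | trans-(2R,3R)-Benzodioxane aldehyde (TBS, Bn protected) | COc1cc([C@H]2Oc3cc(C=O)cc(OC)c3O[C@@H]2COCc4ccccc4)ccc1O[Si](C)(C)C(C)(C)C | intermediate |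
| 8 | 2,4,6-Trihydroxyacetophenone | CC(=O)c1c(O)cc(O)cc1O | starting material |
| 9 | Chalcone (free phenols, CH2OBn) | COc1cc([C@H]2Oc3cc(/C=C/C(=O)c5c(O)cc(O)cc5O)cc(OC)c3O[C@@H]2COCc4ccccc4)ccc1O | intermediate |
| 10 | O-Benzyl flavone | COc1cc([C@H]2Oc3cc(-c5cc(=O)c6c(O)cc(O)cc6o5)cc(OC)c3O[C@@H]2COCc4ccccc4)ccc1O | intermediate |
| 11 | 5'-Methoxyhydnocarpin | COc1cc([C@H]2Oc3cc(-c4cc(=O)c5c(O)cc(O)cc5o4)cc(OC)c3O[C@@H]2CO)ccc1O | target |

**Total steps:** 7. **Longest linear sequence:** 7 steps (1 → 2 → 4 → 6 → 7 → 9 → 10 → 11).

**Three steps most likely to fail**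
1. **Step 4 (new electrochemical cyclization).** Risks are over-oxidation, enol-ether formation by loss of the C3–H, and a poor trans:cis ratio.
   Fallback (known chemistry): remove the TBS group from 6 with TBAF, then oxidize the free 4-alkylguaiacol with DDQ (or Ag2O) to the p-quinone methide, which the neighbouring 3-OH traps. Any cis isomer is equilibrated to trans by acid-mediated ionization.
2. **Step 3 (Mitsunobu on the hindered 2,6-disubstituted phenol).** Risks are low conversion, elimination, and reaction at the 3-OH.
   Fallback: convert 4 to its mesylate, then displace it with the phenoxide of 5 (Cs2CO3, 18-crown-6, DMF, 60 °C). This is a pre-activated SN2 with the same inversion.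
3. **Steps 5–6 (polyphenol Claisen–Schmidt and I2/DMSO).** Risks are low yield, iodination of the free phenols, and base- or acid-induced ionization of the p-hydroxybenzyl aryl ether.
   Fallback: use 2-hydroxy-4,6-bis(MOM-oxy)acetophenone (from 8) in a mild Ba(OH)2/MeOH condensation. Run I2/DMSO on the protected chalcone, then remove the MOM groups with HCl/MeOH after hydrogenolysis.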